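**Strategy**

Everything rests on disconnecting the aryl ether bond between O1 and C8a of the chromanone. In ring A, C8a sits ortho to the C4 carbonyl carried by C4a and meta to the methoxy group on C7, so this bond is that of a vinylogous ester and C8a is an activated SNAr site. The key step closes the pyranone ring C in one operation by addition–elimination of a C2 alkoxide at a C8a–F carbon; the C2–O bond is never broken, so the S configuration set earlier is carried into the flavanone. The precursor is an open-chain (S)-β-hydroxy ketone, the asymmetric Mukaiyama aldol of a 2-arylbenzofuran-5-carbaldehyde with 2-fluoro-4-methoxyacetophenone.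

Key step: step 4

Remark on numbering: atom labels are those of the chroman-4-one (O1, C2, C3, C4, C4a, C5 to C8, C8a); ring A is its benzo ring and ring C its pyranone ring. The target is 2S.

Assumption: in the SiCl4/bisphosphoramide aldol the (R,R)-catalyst is taken to direct silyl enol ethers to the Re face of aromatic aldehydes, so the (S,S)-catalyst is used for the Si-face attack that gives the S alcohol; should the sense be the reverse, the antipodal catalyst is used.

**Route**

Step 1
Reactants: 1 4-hydroxy-3-iodobenzaldehyde; 2 1-ethynyl-4-methoxybenzene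
Product: 4 2-(4-methoxyphenyl)-1-benzofuran-5-carbaldehyde, via o-alkynylphenol 3 (not isolated)
Conditions: PdCl2(PPh3)2 (3 mol %), CuI (5 mol %), Et3N, DMF, 70 °C, argon
Reagents that add atoms: none
Why: Sonogashira coupling of the aryl iodide with the terminal alkyne should give o-alkynylphenol 3, whose phenol oxygen then adds 5-endo-dig to the metal-activated triple bond (Sonogashira/heteroannulation domino, the standard entry to 2-arylbenzofurans from o-iodophenols), the aldehyde staying untouched.

Step 2
Reactants: 5 1-(2-fluoro-4-methoxyphenyl)ethan-1-one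
Product: 6 {[1-(2-fluoro-4-methoxyphenyl)ethenyl]oxy}trimethylsilane
Conditions: TMSOTf, Et3N, CH2Cl2, 0 °C
Reagents that add atoms: trimethylsilyl trifluoromethanesulfonate, C[Si](C)(C)OS(=O)(=O)C(F)(F)F
Why: Soft enolization and O-silylation of a methyl ketone can give only the terminal silyl enol ether, and the aryl fluoride and methyl ether are inert to these conditions.

Step 3
Reactants: 4 2-(4-methoxyphenyl)-1-benzofuran-5-carbaldehyde; 6 {[1-(2-fluoro-4-methoxyphenyl)ethenyl]oxy}trimethylsilane
Product: 8 (3S)-1-(2-fluoro-4-methoxyphenyl)-3-hydroxy-3-[2-(4-methoxyphenyl)-1-benzofuran-5-yl]propan-1-one, via trichlorosilyl ether 7 (not isolated)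
Conditions: SiCl4 (1.5 equiv), (S,S)-bisphosphoramide of Denmark (two N,N'-dimethyl-1,1'-binaphthyl-2,2'-diamine phosphoramide units joined by an N,N'-dimethylpentane-1,5-diamine linker, 5 mol %), i-Pr2NEt (10 mol %), CH2Cl2, −78 °C; then sat. aq. NaHCO3
Reagents that add atoms: silicon tetrachloride, Cl[Si](Cl)(Cl)Cl (its SiCl3 group stands only in intermediate 7 and is lost on work-up)
Why: Mukaiyama aldol under Lewis base activation of SiCl4: the phosphoramide-bound trichlorosilyl cation binds aldehyde 4 and blocks its Re face, enol ether 6 should attack the Si face through an open transition state and set the carbinol carbon (the later C2) as S, and trichlorosilyl ether 7, which cannot revert, is hydrolysed on work-up.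

Step 4
Reactants: 8 (3S)-1-(2-fluoro-4-methoxyphenyl)-3-hydroxy-3-[2-(4-methoxyphenyl)-1-benzofuran-5-yl]propan-1-one
Product: 10 (2S)-7-methoxy-2-[2-(4-methoxyphenyl)-1-benzofuran-5-yl]-2,3-dihydro-4H-chromen-4-one, via potassium alkoxide 9 (not isolated)
Conditions: KHMDS (1.05 equiv), 18-crown-6 (1.1 equiv), THF, −78 → −20 °C; then AcOH
Reagents that add atoms: potassium bis(trimethylsilyl)amide, C[Si](C)(C)[N-][Si](C)(C)C.[K+] (its potassium ion stands only in intermediate 9)
Why: KHMDS removes the hydroxyl proton at −78 °C, and the crown-separated alkoxide 9 should add to the fluorine-bearing carbon C8a to give a Meisenheimer anion whose charge rests on the C4 carbonyl oxygen through C4a, after which fluoride leaves. The closest known reaction type is the intramolecular SNAr etherification of ortho-fluoroaryl ketones (as in the chromone closure of 1-(2-fluoroaryl)-1,3-diketones) together with KHMDS-mediated SNAr of alkoxides on fluoroarenes. The six-membered ring C (O1–C2–C3–C4–C4a–C8a) closes by attack on the sp2 carbon C8a, 6-exo-trig counted on the C8=C8a π bond and equivalent to a 6-endo oxa-Michael addition to the C4=O/C4a=C8a vinylogous acyl fluoride. No new stereocenter forms: C2 keeps the S configuration of 8 because oxygen is the nucleophile and the C2–O bond is not broken. The step needs cyclization to outrun retro-aldol cleavage and E1cB dehydration of the aldolate; low temperature (fragmentation has the higher activation enthalpy), a naked alkoxide and exactly one equivalent of base, which ends as KF so that the flavanone is not left in base, should secure this. The C7 methoxy group is meta to C8a and does not deactivate it by resonance, and the single C–F bond leaves no question of site.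

**Compound list**

1 | 4-hydroxy-3-iodobenzaldehyde | O=Cc1ccc(O)c(I)c1 | starting material
2 | 1-ethynyl-4-methoxybenzene (4-ethynylanisole) | C#Cc1ccc(OC)cc1 | starting material
3 | 4-hydroxy-3-[(4-methoxyphenyl)ethynyl]benzaldehyde (not isolated) | COc1ccc(C#Cc2cc(C=O)ccc2O)cc1 | intermediate
4 | 2-(4-methoxyphenyl)-1-benzofuran-5-carbaldehyde | COc1ccc(-c2cc3cc(C=O)ccc3o2)cc1 | intermediate
5 | 1-(2-fluoro-4-methoxyphenyl)ethan-1-one | CC(=O)c1ccc(OC)cc1F | starting material
6 | {[1-(2-fluoro-4-methoxyphenyl)ethenyl]oxy}trimethylsilane | C=C(O[Si](C)(C)C)c1ccc(OC)cc1F | intermediate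
7 | (3S)-1-(2-fluoro-4-methoxyphenyl)-3-[2-(4-methoxyphenyl)-1-benzofuran-5-yl]-3-[(trichlorosilyl)oxy]propan-1-one (not isolated) | COc1ccc(-c2cc3cc([C@@H](O[Si](Cl)(Cl)Cl)CC(=O)c4ccc(OC)cc4F)ccc3o2)cc1 | intermediate
8 | (3S)-1-(2-fluoro-4-methoxyphenyl)-3-hydroxy-3-[2-(4-methoxyphenyl)-1-benzofuran-5-yl]propan-1-one | COc1ccc(-c2cc3cc([C@@H](O)CC(=O)c4ccc(OC)cc4F)ccc3o2)cc1 | intermediate
9 | potassium (1S)-3-(2-fluoro-4-methoxyphenyl)-1-[2-(4-methoxyphenyl)-1-benzofuran-5-yl]-3-oxopropan-1-olate (not isolated) | COc1ccc(-c2cc3cc([C@@H]([O-])CC(=O)c4ccc(OC)cc4F)ccc3o2)cc1.[K+] | intermediate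
10 | (2S)-7-methoxy-2-[2-(4-methoxyphenyl)-1-benzofuran-5-yl]-2,3-dihydro-4H-chromen-4-one | COc1ccc(-c2cc3cc([C@@H]4CC(=O)c5ccc(OC)cc5O4)ccc3o2)cc1 | target

**Count**

Total step count: 4. Longest linear sequence: 3 steps (step 1 or step 2, then step 3, then step 4).

**Steps most likely to fail**

Step 4. The alkoxide may fragment by retro-aldol and recombine, or the ketone may enolize and lose hydroxide to give the chalcone, so that enantiopurity or material is lost before the ring closes. The fallback sets out from aldehyde 4 and closes the same O1–C8a bond at the alcohol oxidation level, where no retro-aldol is possible. Purchased 1-(2-bromo-4-methoxyphenyl)ethan-1-one F1 would be turned into its silyl enol ether {[1-(2-bromo-4-methoxyphenyl)ethenyl]oxy}trimethylsilane F2 (TMSOTf, Et3N, CH2Cl2, 0 °C). The aldol of step 3 with 4 would then pass through the trichlorosilyl ether of the bromo aldol F3 and give, after work-up, (3S)-1-(2-bromo-4-methoxyphenyl)-3-hydroxy-3-[2-(4-methoxyphenyl)-1-benzofuran-5-yl]propan-1-one F4. NaBH4 (MeOH, 0 °C) would reduce the ketone to (1S)-3-(2-bromo-4-methoxyphenyl)-1-[2-(4-methoxyphenyl)-1-benzofuran-5-yl]propane-1,3-diol F5, as both C3 epimers. Intramolecular Ullmann etherification (CuI, 3,4,7,8-tetramethyl-1,10-phenanthroline, Cs2CO3, toluene, 110 °C) should then give (2S)-7-methoxy-2-[2-(4-methoxyphenyl)-1-benzofuran-5-yl]-3,4-dihydro-2H-chromen-4-ol F6; only the C1 hydroxyl can reach the C–Br carbon through a six-membered ring. Dess–Martin periodinane (CH2Cl2, NaHCO3, rt) would oxidize the C4 alcohol under neutral conditions, and the route comes back at target 10.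

Step 3. Facial selectivity may be poor, or the addition slow, because the enol ether carries an ortho substituent and the aldehyde is electron-rich. The fallback sets out from aldehyde 4 and ketone 5 and replaces the aldol by a formal asymmetric hydration of an enone. Claisen–Schmidt condensation (Ba(OH)2, EtOH, rt) would give the chalcone (2E)-1-(2-fluoro-4-methoxyphenyl)-3-[2-(4-methoxyphenyl)-1-benzofuran-5-yl]prop-2-en-1-one F7. Copper-catalysed enantioselective conjugate borylation (CuCl, NaOt-Bu, the Josiphos enantiomer that gives the S boronate, B2pin2, MeOH, THF, rt) would give (3S)-1-(2-fluoro-4-methoxyphenyl)-3-[2-(4-methoxyphenyl)-1-benzofuran-5-yl]-3-(4,4,5,5-tetramethyl-1,3,2-dioxaborolan-2-yl)propan-1-one F8. Oxidation of the C–B bond with retention (NaBO3·4H2O, THF/H2O, rt) comes back to the route at aldol 8.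

Step 1. Oxidative dimerization of the alkyne may consume 2, or the cyclization may stall at alkynylphenol 3 because the para-formyl group lowers the nucleophilicity of the phenol. The fallback sets out from 1 and 2 and uses a palladium-free Castro–Stephens benzofuran synthesis. Alkyne 2 would be converted into [(4-methoxyphenyl)ethynyl]copper F9 (CuI, aq. NH3, EtOH, rt), which has no free alkyne left to dimerize. Heating F9 with iodophenol 1 in pyridine at reflux should couple and cyclize in one operation, and the route comes back at aldehyde 4.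

**Further compounds**

F1 | step 4 | 1-(2-bromo-4-methoxyphenyl)ethan-1-one (purchased) | CC(=O)c1ccc(OC)cc1Br
F2 | step 4 | {[1-(2-bromo-4-methoxyphenyl)ethenyl]oxy}trimethylsilane | C=C(O[Si](C)(C)C)c1ccc(OC)cc1Br
F3 | step 4 | (3S)-1-(2-bromo-4-methoxyphenyl)-3-[2-(4-methoxyphenyl)-1-benzofuran-5-yl]-3-[(trichlorosilyl)oxy]propan-1-one (not isolated) | COc1ccc(-c2cc3cc([C@@H](O[Si](Cl)(Cl)Cl)CC(=O)c4ccc(OC)cc4Br)ccc3o2)cc1
F4 | step 4 | (3S)-1-(2-bromo-4-methoxyphenyl)-3-hydroxy-3-[2-(4-methoxyphenyl)-1-benzofuran-5-yl]propan-1-one | COc1ccc(-c2cc3cc([C@@H](O)CC(=O)c4ccc(OC)cc4Br)ccc3o2)cc1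
F5 | step 4 | (1S)-3-(2-bromo-4-methoxyphenyl)-1-[2-(4-methoxyphenyl)-1-benzofuran-5-yl]propane-1,3-diol (both C3 epimers) | COc1ccc(-c2cc3cc([C@@H](O)CC(O)c4ccc(OC)cc4Br)ccc3o2)cc1
F6 | step 4 | (2S)-7-methoxy-2-[2-(4-methoxyphenyl)-1-benzofuran-5-yl]-3,4-dihydro-2H-chromen-4-ol (both C4 epimers) | COc1ccc(-c2cc3cc([C@@H]4CC(O)c5ccc(OC)cc5O4)ccc3o2)cc1
F7 | step 3 | (2E)-1-(2-fluoro-4-methoxyphenyl)-3-[2-(4-methoxyphenyl)-1-benzofuran-5-yl]prop-2-en-1-one | COc1ccc(-c2cc3cc(/C=C/C(=O)c4ccc(OC)cc4F)ccc3o2)cc1
F8 | step 3 | (3S)-1-(2-fluoro-4-methoxyphenyl)-3-[2-(4-methoxyphenyl)-1-benzofuran-5-yl]-3-(4,4,5,5-tetramethyl-1,3,2-dioxaborolan-2-yl)propan-1-one | COc1ccc(-c2cc3cc([C@@H](B4OC(C)(C)C(C)(C)O4)CC(=O)c5ccc(OC)cc5F)ccc3o2)cc1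
F9 | step 1 | [(4-methoxyphenyl)ethynyl]copper | COc1ccc(C#C[Cu])cc1
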